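**Plan**

Numbering used: ring C1 (C=O), C2=C3, C4 (CH–OMe), C5 (CH2), C6 (quaternary); side chain C7 (CH–CH3), C8 (CH(OH)Ar).
Retrosynthesis cuts, in order: O–Si at C8, the C6–allyl bond, the two ring bonds C2=C3 and C4–C5 together, the C1/C2 and C5 carbons on C6, and last C7–C8.
Enabling feature: the only alicyclic ring is a 4-methoxycyclohex-2-en-1-one in which C3/C4 are the carbonyl carbon and the O-bearing α-carbon of methoxyacetaldehyde, and C5 is the β-carbon of an α-methylene methyl ketone (C5=C6–C1(=O)–C2H3). The ring is thus the retron of a conjugate addition (C4–C5) followed by an aldol condensation (C2=C3).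
Forward: syn aldol (C7–C8), N-methoxy-N-methylamide, silyl ether, acyl-anion addition and methylenation give the chiral α-methylene ketone; an amine-catalysed [4+2] annulation with methoxyacetaldehyde then builds the ring; α′-allylation creates the quaternary centre; desilylation ends the route.
Stereochemistry: C7 and C8 from the oxazolidinone auxiliary; C4 from the chiral amine catalyst; C6 from the ring (allyl enters anti to the C4 methoxy group), reinforced by allylic 1,3-strain control from C7.

Key step: step 6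

Assumption: the enamine of methoxyacetaldehyde is taken to react as its E, s-trans isomer on the face remote from the CPh2(OSiMe3) group, as for other aldehydes with this catalyst class; on this model the (R)-catalyst gives (4S).
Remark: in the titanium–aluminium methylidene reagent of step 5 the chloride bridges titanium and aluminium through a dative contact; its structure is drawn with the Ti–Cl σ bond only.

**Route**

Step 1
Reactants: 1 (S)-4-benzyl-3-propanoyloxazolidin-2-one; 2 3,4-dimethoxybenzaldehyde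
Product: 4 (S)-4-benzyl-3-[(2S,3S)-3-(3,4-dimethoxyphenyl)-3-hydroxy-2-methylpropanoyl]oxazolidin-2-one, via Z-dibutylboron enolate 3 (not isolated)
Conditions: Bu2BOTf, iPr2NEt, CH2Cl2, 0 °C; then 2, −78 → 0 °C; pH 7 buffer, MeOH, H2O2
Reagents that add atoms: none
Why: Boron-mediated Evans syn aldol, in which the Z-boron enolate reacts through a closed chair transition state with one enolate face blocked by the benzyl group of the (S)-auxiliary, so that C7 and C8 should form as the (2S,3S) syn pair.

Step 2
Reactants: 4 (S)-4-benzyl-3-[(2S,3S)-3-(3,4-dimethoxyphenyl)-3-hydroxy-2-methylpropanoyl]oxazolidin-2-one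
Product: 5 (2S,3S)-3-(3,4-dimethoxyphenyl)-3-hydroxy-N-methoxy-N,2-dimethylpropanamide
Conditions: MeNH(OMe)·HCl, AlMe3, CH2Cl2, −10 °C → rt; aq. KNaC4H4O6
Reagents that add atoms: N,O-dimethylhydroxylamine hydrochloride, CNOC.Cl
Why: Aluminium amide transamination of the N-acyloxazolidinone (Weinreb amide formation), assisted by the free β-hydroxyl group, should cleave only the exocyclic acyl–nitrogen bond and leave both stereocentres untouched.

Step 3
Reactants: 5 (2S,3S)-3-(3,4-dimethoxyphenyl)-3-hydroxy-N-methoxy-N,2-dimethylpropanamide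
Product: 6 (2S,3S)-3-[(tert-butyldimethylsilyl)oxy]-3-(3,4-dimethoxyphenyl)-N-methoxy-N,2-dimethylpropanamide
Conditions: TBSOTf, 2,6-lutidine, CH2Cl2, −78 → 0 °C
Reagents that add atoms: tert-butyldimethylsilyl trifluoromethanesulfonate, CC(C)(C)[Si](C)(C)OS(=O)(=O)C(F)(F)F
Why: Standard silyl ether protection with a silyl triflate and a hindered pyridine base masks the benzylic hydroxyl, which would otherwise close onto the later C1 ketone as a lactol and interfere with the enolate chemistry.

Step 4
Reactants: 6 (2S,3S)-3-[(tert-butyldimethylsilyl)oxy]-3-(3,4-dimethoxyphenyl)-N-methoxy-N,2-dimethylpropanamide; 7 ethyl vinyl ether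
Product: 9 (4S,5S)-5-[(tert-butyldimethylsilyl)oxy]-5-(3,4-dimethoxyphenyl)-2-ethoxy-4-methylpent-1-en-3-one, via 1-ethoxyvinyllithium 8 (not isolated)
Conditions: 7, t-BuLi, THF, −78 → 0 °C; then 6, −78 → −20 °C; aq. NH4Cl
Reagents that add atoms: none
Why: Acylation of an α-alkoxyvinyllithium (acyl anion equivalent) by a Weinreb amide should stop at the ketone through the stable lithium chelate, attaching the masked acetyl carbons C1 and C2 to C6 without over-addition or epimerisation.

Step 5
Reactants: 9 (4S,5S)-5-[(tert-butyldimethylsilyl)oxy]-5-(3,4-dimethoxyphenyl)-2-ethoxy-4-methylpent-1-en-3-one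
Product: 11 (4R,5S)-5-[(tert-butyldimethylsilyl)oxy]-5-(3,4-dimethoxyphenyl)-4-methyl-3-methylidenepentan-2-one, via 2-ethoxydiene 10 (not isolated)
Conditions: Cp2Ti(μ-Cl)(μ-CH2)AlMe2 (Tebbe reagent), pyridine, THF–toluene, −40 → 0 °C; aq. NaOH; then oxalic acid, THF–H2O, 0 °C
Reagents that add atoms: Tebbe reagent Cp2Ti(μ-Cl)(μ-CH2)AlMe2, C[Al](C)C[Ti](Cl)(C1C=CC=C1)C1C=CC=C1; water, O
Why: Non-basic titanium methylidene (Tebbe) methylenation should convert the hindered, epimerisable ketone into the C6=C5 methylidene without enolisation, and mild aqueous acid then hydrolyses the electron-rich 2-ethoxy enol ether (protonation at its terminal CH2, the future C2 methyl) to unveil the C1 methyl ketone.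

Step 6
Reactants: 11 (4R,5S)-5-[(tert-butyldimethylsilyl)oxy]-5-(3,4-dimethoxyphenyl)-4-methyl-3-methylidenepentan-2-one; 12 methoxyacetaldehyde
Product: 15 (4S)-6-{(1S,2R)-1-[(tert-butyldimethylsilyl)oxy]-1-(3,4-dimethoxyphenyl)propan-2-yl}-4-methoxycyclohex-2-en-1-one (both C6 epimers), via keto aldehyde 13 (not isolated), via aldol 14 (not isolated)
Conditions: (R)-2-[diphenyl(trimethylsilyloxy)methyl]pyrrolidine (20 mol%), ethyl 3,4-dihydroxybenzoate (20 mol%), 12 (slow addition), toluene, 4 °C → rt; concentrate; then KOH (0.1 M aq.), Bu4NOH (cat.), THF–Et2O, 0 °C → rt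
Reagents that add atoms: none
Why: The amine condenses with 12 to an E enamine whose α-carbon adds to the unsubstituted CH2 terminus (C5) of the α-methylene ketone 11, activated by hydrogen bonding to the catechol co-catalyst, and hydrolysis releases keto aldehyde 13 (C4–C5 bond). Hydroxide then generates the methyl ketone enolate, which closes the ring onto the aldehyde by a 6-(enolendo)-exo-trig aldol addition to 14 and loses water by E1cB to form the C2=C3 bond. The closest known reaction type is the diarylprolinol-ether-catalysed Michael addition of aldehydes to vinyl ketones followed by aldol condensation (an organocatalytic Robinson-type annulation to 4-substituted cyclohex-2-enones), with α-alkoxy aldehydes established as donors for this catalyst class. C4 is set under catalyst control: the CPh2(OSiMe3) group shields one face of the enamine so that the (R)-catalyst should deliver C5 to the face that gives (4S), independent of the remote C7 and C8 centres because C5 is not prochiral. C6 forms without control, which is harmless because it is made planar again in step 7. The step needs the cross-addition to outrun self-aldol of 12 (slow addition, hydrogen-bond activation of the enone) and needs C4 not to epimerise before ring closure, which the fast intramolecular aldol, the only ring size geometrically available, should secure.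

Step 7
Reactants: 15 (4S)-6-{(1S,2R)-1-[(tert-butyldimethylsilyl)oxy]-1-(3,4-dimethoxyphenyl)propan-2-yl}-4-methoxycyclohex-2-en-1-one (both C6 epimers); 16 allyl bromide
Product: 18 (4S,6S)-6-{(1S,2R)-1-[(tert-butyldimethylsilyl)oxy]-1-(3,4-dimethoxyphenyl)propan-2-yl}-4-methoxy-6-(prop-2-en-1-yl)cyclohex-2-en-1-one, via lithium dienolate 17 (not isolated)
Conditions: LiN(iPr)2, THF, −78 °C; DMPU, 16, −78 → −30 °C
Reagents that add atoms: none
Why: Kinetic α′-deprotonation at C6 gives the cross-conjugated lithium dienolate, and enolate C-alkylation should occur on the ring face anti to the C4 methoxy group, which is also the face anti to the bulky CH(OTBS)Ar group when the C7–H bond eclipses the C1–OLi bond to avoid allylic 1,3-strain, so both elements place the allyl group as required for (6S).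

Step 8
Reactants: 18 (4S,6S)-6-{(1S,2R)-1-[(tert-butyldimethylsilyl)oxy]-1-(3,4-dimethoxyphenyl)propan-2-yl}-4-methoxy-6-(prop-2-en-1-yl)cyclohex-2-en-1-one
Product: 19 (4S,6S)-6-[(1S,2R)-1-(3,4-dimethoxyphenyl)-1-hydroxypropan-2-yl]-4-methoxy-6-(prop-2-en-1-yl)cyclohex-2-en-1-one
Conditions: Bu4NF, AcOH, THF, 0 °C → rt
Reagents that add atoms: none
Why: Fluoride-mediated silyl ether cleavage, buffered with acetic acid to keep the enone away from strongly basic conditions, should release the C8 alcohol without affecting any stereocentre.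

**Compound list**

1 | (S)-4-benzyl-3-propanoyloxazolidin-2-one | CCC(=O)N1[C@@H](Cc2ccccc2)COC1=O | starting material
2 | 3,4-dimethoxybenzaldehyde | COc1ccc(C=O)cc1OC | starting material
3 | Z-dibutylboron enolate of 1 | C/C=C(\OB(CCCC)CCCC)N1[C@@H](Cc2ccccc2)COC1=O | intermediate
4 | (S)-4-benzyl-3-[(2S,3S)-3-(3,4-dimethoxyphenyl)-3-hydroxy-2-methylpropanoyl]oxazolidin-2-one | C[C@@H]([C@H](O)c1ccc(OC)c(OC)c1)C(=O)N1[C@@H](Cc2ccccc2)COC1=O | intermediate
5 | (2S,3S)-3-(3,4-dimethoxyphenyl)-3-hydroxy-N-methoxy-N,2-dimethylpropanamide | C[C@@H]([C@H](O)c1ccc(OC)c(OC)c1)C(=O)N(C)OC | intermediate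
6 | (2S,3S)-3-[(tert-butyldimethylsilyl)oxy]-3-(3,4-dimethoxyphenyl)-N-methoxy-N,2-dimethylpropanamide | C[C@@H]([C@H](O[Si](C)(C)C(C)(C)C)c1ccc(OC)c(OC)c1)C(=O)N(C)OC | intermediate
7 | ethyl vinyl ether | C=COCC | starting material
8 | 1-ethoxyvinyllithium | [Li]C(=C)OCC | intermediate
9 | (4S,5S)-5-[(tert-butyldimethylsilyl)oxy]-5-(3,4-dimethoxyphenyl)-2-ethoxy-4-methylpent-1-en-3-one | C=C(OCC)C(=O)[C@@H](C)[C@H](O[Si](C)(C)C(C)(C)C)c1ccc(OC)c(OC)c1 | intermediate
10 | tert-butyl{[(1S,2R)-1-(3,4-dimethoxyphenyl)-4-ethoxy-2-methyl-3-methylidenepent-4-en-1-yl]oxy}dimethylsilane | C=C(OCC)C(=C)[C@@H](C)[C@H](O[Si](C)(C)C(C)(C)C)c1ccc(OC)c(OC)c1 | intermediate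
11 | (4R,5S)-5-[(tert-butyldimethylsilyl)oxy]-5-(3,4-dimethoxyphenyl)-4-methyl-3-methylidenepentan-2-one | CC(=O)C(=C)[C@@H](C)[C@H](O[Si](C)(C)C(C)(C)C)c1ccc(OC)c(OC)c1 | intermediate
12 | methoxyacetaldehyde | COCC=O | starting material
13 | (2S,5R,6S)-4-acetyl-6-[(tert-butyldimethylsilyl)oxy]-6-(3,4-dimethoxyphenyl)-2-methoxy-5-methylhexanal (both C4 epimers) | CC(=O)C(C[C@H](OC)C=O)[C@@H](C)[C@H](O[Si](C)(C)C(C)(C)C)c1ccc(OC)c(OC)c1 | intermediate
14 | (4S)-6-{(1S,2R)-1-[(tert-butyldimethylsilyl)oxy]-1-(3,4-dimethoxyphenyl)propan-2-yl}-3-hydroxy-4-methoxycyclohexan-1-one (epimers at C3 and C6) | O=C1CC(O)[C@@H](OC)CC1[C@@H](C)[C@H](O[Si](C)(C)C(C)(C)C)c1ccc(OC)c(OC)c1 | intermediate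
15 | (4S)-6-{(1S,2R)-1-[(tert-butyldimethylsilyl)oxy]-1-(3,4-dimethoxyphenyl)propan-2-yl}-4-methoxycyclohex-2-en-1-one (both C6 epimers) | O=C1C=C[C@@H](OC)CC1[C@@H](C)[C@H](O[Si](C)(C)C(C)(C)C)c1ccc(OC)c(OC)c1 | intermediate
16 | allyl bromide | C=CCBr | starting material
17 | lithium (4S)-2-{(1S,2R)-1-[(tert-butyldimethylsilyl)oxy]-1-(3,4-dimethoxyphenyl)propan-2-yl}-4-methoxycyclohexa-1,5-dien-1-olate | [Li]OC1=C([C@@H](C)[C@H](O[Si](C)(C)C(C)(C)C)c2ccc(OC)c(OC)c2)C[C@H](OC)C=C1 | intermediate
18 | (4S,6S)-6-{(1S,2R)-1-[(tert-butyldimethylsilyl)oxy]-1-(3,4-dimethoxyphenyl)propan-2-yl}-4-methoxy-6-(prop-2-en-1-yl)cyclohex-2-en-1-one | C=CC[C@@]1([C@@H](C)[C@H](O[Si](C)(C)C(C)(C)C)c2ccc(OC)c(OC)c2)C[C@H](OC)C=CC1=O | intermediate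
19 | (4S,6S)-6-[(1S,2R)-1-(3,4-dimethoxyphenyl)-1-hydroxypropan-2-yl]-4-methoxy-6-(prop-2-en-1-yl)cyclohex-2-en-1-one | C=CC[C@@]1([C@@H](C)[C@H](O)c2ccc(OC)c(OC)c2)C[C@H](OC)C=CC1=O | target

**Summary**

Total step count: 8. Longest linear sequence: 8 steps (from 1 and 2; 7, 12 and 16 are commercial inputs).

Three steps most likely to fail:

1. Step 6. Conjugate addition to the α-branched enone may be slower than self-condensation of the aldehyde, and the α-methoxy aldehyde centre may epimerise by enolisation before ring closure. The fallback sets out from 11 and comes back at 15. Aldehyde 12 is silylated (Me3SiCl, Et3N, NaI, MeCN) to 1-methoxy-2-(trimethylsilyloxy)ethene F1, which is added to 11 in a Lewis-acid-mediated Mukaiyama–Michael reaction (BF3·OEt2, CH2Cl2, −78 °C) to give 13 without control at the methoxy-bearing carbon. Aldol condensation through 14 (aq. KOH, Bu4NOH, THF–Et2O) should then give 15 together with its C4 epimer, (4R)-6-{(1S,2R)-1-[(tert-butyldimethylsilyl)oxy]-1-(3,4-dimethoxyphenyl)propan-2-yl}-4-methoxycyclohex-2-en-1-one F2; the two are diastereomers and would be separated by chromatography.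

2. Step 7. Deprotonation may occur at the γ-position (C4) instead of C6, O-allylation may compete, or face selection at the fully substituted enolate carbon may be insufficient. The fallback sets out from 15 and comes back at 18. Treatment with KN(SiMe3)2 and allyl chloroformate (THF, −78 °C) gives the allyl dienol carbonate, allyl (4S)-2-{(1S,2R)-1-[(tert-butyldimethylsilyl)oxy]-1-(3,4-dimethoxyphenyl)propan-2-yl}-4-methoxycyclohexa-1,5-dien-1-yl carbonate F3. Decarboxylative allylation with Pd2(dba)3 (a zerovalent palladium source) and (R)-4-tert-butyl-2-[2-(diphenylphosphino)phenyl]-4,5-dihydrooxazole in toluene at rt forms the C6–allyl bond from a palladium allyl enolate. The ligand enantiomer is chosen by analogy with 2-alkyl-2-allylcyclohexanones so that catalyst and substrate preferences reinforce each other.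

3. Step 5. Methylenation of the hindered, cross-conjugated ketone may be incomplete, or the centre α to the ketone may epimerise. The fallback sets out from 6 and comes back at 10 and then 11. MeMgBr (THF, 0 °C) converts 6 into (3S,4S)-4-[(tert-butyldimethylsilyl)oxy]-4-(3,4-dimethoxyphenyl)-3-methylbutan-2-one F4. Kinetic enolisation towards the methyl group and triflation (KN(SiMe3)2, PhNTf2, THF, −78 °C) give (3S,4S)-4-[(tert-butyldimethylsilyl)oxy]-4-(3,4-dimethoxyphenyl)-3-methylbut-1-en-2-yl trifluoromethanesulfonate F5. Stille coupling with tributyl(1-ethoxyvinyl)stannane (Pd(PPh3)4, LiCl, THF, reflux) gives diene 10, which is hydrolysed with oxalic acid as in step 5 to 11.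

**Further compounds**

F1 | step 6 | 1-methoxy-2-(trimethylsilyloxy)ethene (E/Z mixture) | COC=CO[Si](C)(C)C
F2 | step 6 | (4R)-6-{(1S,2R)-1-[(tert-butyldimethylsilyl)oxy]-1-(3,4-dimethoxyphenyl)propan-2-yl}-4-methoxycyclohex-2-en-1-one (both C6 epimers) | O=C1C=C[C@H](OC)CC1[C@@H](C)[C@H](O[Si](C)(C)C(C)(C)C)c1ccc(OC)c(OC)c1
F3 | step 7 | allyl (4S)-2-{(1S,2R)-1-[(tert-butyldimethylsilyl)oxy]-1-(3,4-dimethoxyphenyl)propan-2-yl}-4-methoxycyclohexa-1,5-dien-1-yl carbonate | C=CCOC(=O)OC1=C([C@@H](C)[C@H](O[Si](C)(C)C(C)(C)C)c2ccc(OC)c(OC)c2)C[C@H](OC)C=C1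
F4 | step 5 | (3S,4S)-4-[(tert-butyldimethylsilyl)oxy]-4-(3,4-dimethoxyphenyl)-3-methylbutan-2-one | CC(=O)[C@@H](C)[C@H](O[Si](C)(C)C(C)(C)C)c1ccc(OC)c(OC)c1
F5 | step 5 | (3S,4S)-4-[(tert-butyldimethylsilyl)oxy]-4-(3,4-dimethoxyphenyl)-3-methylbut-1-en-2-yl trifluoromethanesulfonate | C=C(OS(=O)(=O)C(F)(F)F)[C@@H](C)[C@H](O[Si](C)(C)C(C)(C)C)c1ccc(OC)c(OC)c1
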